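**Retrosynthetic overview**
1. Rings A and B are bought as aromatics. Ring C is the only ring made, and it is closed last.
2. 11 is opened at O1–C2 to the fully unprotected (E)-chalcone 10. In the forward direction this is a catalytic enantioselective oxa-Michael closure, a small-molecule counterpart of chalcone isomerase, and it sets C2 as (S) in the final step.
3. 10 is cut at Cα=Cβ into the tetralithium polyanion of the unprotected ketone 3 and the bis-Boc aldehyde 6. Both Boc groups leave in the same flask.
4. 3 and 5 come from direct phenolate C-prenylation of 1 and 4 with prenyl bromide 2.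

Assumption: the quinidine-derived catalyst is taken to give the (2S) product. The sense is checked by circular dichroism on the first run, and if it is reversed the commercial quinine-derived pseudo-enantiomer is used in the same step.

Numbering: in chalcones the primed positions are on ring A (ketone side). In flavanones the primed positions are on ring B.

**Step 1**
Reactants: 1 2,4,6-trihydroxyacetophenone; 2 prenyl bromide (1-bromo-3-methylbut-2-ene)
Product: 3 1-[2,4,6-trihydroxy-3,5-bis(3-methylbut-2-enyl)phenyl]ethanone
Conditions: 2 (2.1 equiv), KOH (2.2 equiv), H2O, 0 °C → rt, 4 h; acidify, chromatography (expected 30–40%)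
Reagents that add atoms: prenyl bromide, CC(C)=CCBr
Why: This is a Friedel–Crafts-type C-alkylation of the ambident phloroglucinolate, the chemical equivalent of an aromatic prenyltransferase, in which water hydrogen-bonds the phenoxide oxygens so the soft allylic bromide is taken by the two equivalent ring carbons C3 and C5, and limiting 2 to two equivalents holds back geminal over-prenylation, as in the classical preparation of deoxyhumulone-type hop acids.

**Step 2**
Reactants: 4 2,4-dihydroxybenzaldehyde; 2 prenyl bromide
Product: 5 2,4-dihydroxy-3-(3-methylbut-2-enyl)benzaldehyde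
Conditions: 2 (1.1 equiv), KOH (1.2 equiv), H2O, 0 °C → rt, 12 h; acidify, chromatography (expected 25–35%)
Reagents that add atoms: prenyl bromide, CC(C)=CCBr
Why: This is the same phenolate C-alkylation, and C3, flanked by both oxygens, is the most nucleophilic carbon of the resorcinolate, so the 3-prenyl isomer is the main C-alkylated product and is separated from the 5-prenyl and 4-O-prenyl by-products.

**Step 3**
Reactants: 5 2,4-dihydroxy-3-(3-methylbut-2-enyl)benzaldehyde
Product: 6 2,4-bis(tert-butoxycarbonyloxy)-3-(3-methylbut-2-enyl)benzaldehyde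
Conditions: Boc2O (2.2 equiv), 4-(dimethylamino)pyridine (5 mol%), iPr2NEt (0.2 equiv), THF, 0 °C → rt, 2 h (expected 90%)
Reagents that add atoms: di-tert-butyl dicarbonate (Boc2O), CC(C)(C)OC(=O)OC(=O)OC(C)(C)C
Why: This nucleophile-catalysed O-acylation to aryl carbonates removes the two acidic protons, switches off the phenoxide donation that would deaden the aldehyde, and places an ortho carbonate that later serves as an internal leaving-group relay.

**Step 4**
Reactants: 3 1-[2,4,6-trihydroxy-3,5-bis(3-methylbut-2-enyl)phenyl]ethanone; 6 2,4-bis(tert-butoxycarbonyloxy)-3-(3-methylbut-2-enyl)benzaldehyde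
Product: 10 (E)-2',4',6',2,4-pentahydroxy-3',5',3-triprenylchalcone, via tetralithium polyanion 7 (not isolated), via Boc-shifted aldol carbonate 8 (not isolated), via 4-O-Boc chalcone 9 (not isolated)
Conditions: 3, LiN(SiMe3)2 (4.1 equiv), THF, −78 → −10 °C; 6, −78 → 0 °C; NaOMe (3 equiv), MeOH, 0 °C, 30 min; pour into ice-cold 1 N HCl/EtOAc, Ar, dark; fast chromatography or crystallisation (expected 45–55%)
Reagents that add atoms: none
Why: This is a telescoped chain of known reaction types, in which exhaustive lithiation of a polyhydroxyacetophenone gives a C-nucleophilic enolate (7) that undergoes a directed aldol addition to the aldehyde, the aldolate is trapped irreversibly by alkoxide-triggered O→O Boc migration (8), E1cB loss of tert-butyl carbonate gives the (E)-enone (9), methoxide cleaves the base-labile aryl carbonate and keeps everything in the open polyphenoxide form, and rapid cold acidification delivers the free chalcone before it can close, as in the standard preparation of naringenin chalcone.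

**Step 5**
Reactants: 10 (E)-2',4',6',2,4-pentahydroxy-3',5',3-triprenylchalcone
Product: 11 (2S)-5,7,2',4'-tetrahydroxy-6,8,3'-triprenylflavanone (target)
Conditions: 1-[3,5-bis(trifluoromethyl)phenyl]-3-[(8R,9R)-6'-methoxycinchonan-9-yl]thiourea (quinidine-derived, C29H28F6N4OS, 15 mol%), toluene/CH2Cl2 4:1 (0.05 mol/L), 4 Å sieves, −20 °C, dark, 48–72 h; cold aq. citric acid wash; recrystallise to ≥98% ee (expected 70–80%)
Reagents that add atoms: none
Why: Proposed new method: this is a small-molecule version of the chalcone isomerase reaction (enantioselective intramolecular 6-endo-trig oxa-Michael addition) in which the quinuclidine nitrogen takes the proton of one ortho-hydroxyl of ring A while the thiourea N–H pair and the substrate's own second ortho-hydroxyl hydrogen-bond the enone carbonyl, so that the ion-paired phenoxide adds to the Si face of C-β and sets C2 as (S) before the enol tautomerises; it should work because ring A is symmetric (either ortho-OH gives the same flavanone), the uncatalysed closure is negligible in a cold non-polar solvent, the closed form is favoured since the 5-OH···O=C chelate is kept, and the weak base at −20 °C does not reopen the product, the closest known reaction types being the cinchona-thiourea-catalysed oxa-Michael cyclisation of 2-hydroxyaryl alkylidene β-keto esters to flavanones and the cinchona-alkaloid-catalysed cyclisation of simple 2'-hydroxychalcones.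

**Compound list**
1 | 2,4,6-trihydroxyacetophenone | CC(=O)c1c(O)cc(O)cc1O | starting material
2 | prenyl bromide (1-bromo-3-methylbut-2-ene) | CC(C)=CCBr | starting material
3 | 1-[2,4,6-trihydroxy-3,5-bis(3-methylbut-2-enyl)phenyl]ethanone | CC(=O)c1c(O)c(CC=C(C)C)c(O)c(CC=C(C)C)c1O | intermediate
4 | 2,4-dihydroxybenzaldehyde | O=Cc1ccc(O)cc1O | starting material
5 | 2,4-dihydroxy-3-(3-methylbut-2-enyl)benzaldehyde | O=Cc1ccc(O)c(CC=C(C)C)c1O | intermediate
6 | 2,4-bis(tert-butoxycarbonyloxy)-3-(3-methylbut-2-enyl)benzaldehyde | O=Cc1ccc(OC(=O)OC(C)(C)C)c(CC=C(C)C)c1OC(=O)OC(C)(C)C | intermediate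
7 | tetralithium salt of 3 (three phenoxides and the methyl ketone enolate) | [Li+].[Li+].[Li+].[Li+].C=C([O-])c1c([O-])c(CC=C(C)C)c([O-])c(CC=C(C)C)c1[O-] | intermediate
8 | racemic aldol with the ortho Boc moved to the benzylic oxygen: 1-[4-(tert-butoxycarbonyloxy)-2-hydroxy-3-prenylphenyl]-3-oxo-3-(2,4,6-trihydroxy-3,5-diprenylphenyl)propyl tert-butyl carbonate (present as lithium phenoxides, drawn neutral) | CC(C)=CCc1c(OC(=O)OC(C)(C)C)ccc(C(CC(=O)c2c(O)c(CC=C(C)C)c(O)c(CC=C(C)C)c2O)OC(=O)OC(C)(C)C)c1O | intermediate
9 | (E)-4-(tert-butoxycarbonyloxy)-2',4',6',2-tetrahydroxy-3',5',3-triprenylchalcone (present as lithium phenoxides, drawn neutral) | CC(C)=CCc1c(OC(=O)OC(C)(C)C)ccc(/C=C/C(=O)c2c(O)c(CC=C(C)C)c(O)c(CC=C(C)C)c2O)c1O | intermediate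
10 | (E)-2',4',6',2,4-pentahydroxy-3',5',3-triprenylchalcone | CC(C)=CCc1c(O)ccc(/C=C/C(=O)c2c(O)c(CC=C(C)C)c(O)c(CC=C(C)C)c2O)c1O | intermediate
11 | (2S)-5,7,2',4'-tetrahydroxy-6,8,3'-triprenylflavanone | CC(C)=CCc1c(O)ccc([C@@H]2CC(=O)c3c(O)c(CC=C(C)C)c(O)c(CC=C(C)C)c3O2)c1O | target

**Totals**
Total step count: 5.
Longest linear sequence: 4 steps (4 → 5 → 6 → 10 → 11). The other branch (1 → 3 → 10 → 11) has 3 steps.

**Steps most likely to fail**

**Step 5.**
- Risk: the enantioselectivity on an unprotected, electron-rich chalcone is unproven. The acidic phenols may tie up the base, and slow reopening of the product could erode the ee.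
- Fallback: it sets out from 10 and comes back at 11.
- 10 is closed without chiral control (NaOAc, EtOH, 60 °C) to the racemic flavanone F1.
- F1 is then resolved kinetically by asymmetric transfer hydrogenation (RhCl(C5Me5)[(R,R)-TsDPEN] 1 mol%, HCO2H/Et3N, EtOAc, rt, stopped near 52% conversion).
- The (2R) enantiomer is reduced to the (2R,4R)-cis-flavan-4-ol F2, while the unreacted (2S) ketone 11 is recovered by chromatography.
- The prenyl alkenes are not touched, and the acidic medium prevents racemisation by ring opening.

**Step 4.**
- Risk: the polyanion may be poorly soluble or sluggish, Boc groups may scramble, and 10 may partly close to racemic flavanone during quench and purification.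
- Fallback: it sets out from 3 and 5 and comes back at 10.
- 3 is protected (MOMCl, iPr2NEt, CH2Cl2) to the 2-hydroxy-4,6-bis(methoxymethoxy) ketone F3, and 5 likewise to the bis(methoxymethoxy) aldehyde F4.
- The two are joined by a classical Claisen–Schmidt condensation (KOH, EtOH/H2O, rt) to the tetra-MOM chalcone F5.
- The acetals are removed (3 N HCl, MeOH, 45 °C, dark), which gives the racemic flavanone F1.
- F1 is reopened with concentrated KOH in aqueous EtOH and poured into ice-cold acid to give 10.

**Step 2.**
- Risk: there is three-way competition between C3, C5 and O-alkylation, and the yield is low.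
- Fallback: it sets out from 4 and comes back at 5.
- The free 4-OH is etherified with tert-butyl 2-methylbut-3-en-2-yl carbonate under Pd(PPh3)4 catalysis (THF, 0 °C) to the 4-O-(1,1-dimethylallyl) ether F6.
- Heating (N,N-diethylaniline, 130 °C) brings about an aromatic Claisen rearrangement. It goes to C3 because chelation of the 2-OH to the formyl group makes the C3–C4 bond the more double-bond-like one, and it delivers the prenyl group of 5 with allyl inversion.

**Further compounds**
F1 | step 5 | racemic 5,7,2',4'-tetrahydroxy-6,8,3'-triprenylflavanone | CC(C)=CCc1c(O)ccc(C2CC(=O)c3c(O)c(CC=C(C)C)c(O)c(CC=C(C)C)c3O2)c1O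
F2 | step 5 | (2R,4R)-cis-6,8,3'-triprenylflavan-4,5,7,2',4'-pentaol | CC(C)=CCc1c(O)ccc([C@H]2C[C@@H](O)c3c(O)c(CC=C(C)C)c(O)c(CC=C(C)C)c3O2)c1O
F3 | step 4 | 1-[2-hydroxy-4,6-bis(methoxymethoxy)-3,5-bis(3-methylbut-2-enyl)phenyl]ethanone | CC(=O)c1c(O)c(CC=C(C)C)c(OCOC)c(CC=C(C)C)c1OCOC
F4 | step 4 | 2,4-bis(methoxymethoxy)-3-(3-methylbut-2-enyl)benzaldehyde | O=Cc1ccc(OCOC)c(CC=C(C)C)c1OCOC
F5 | step 4 | (E)-2'-hydroxy-4',6',2,4-tetrakis(methoxymethoxy)-3',5',3-triprenylchalcone | CC(C)=CCc1c(OCOC)ccc(/C=C/C(=O)c2c(O)c(CC=C(C)C)c(OCOC)c(CC=C(C)C)c2OCOC)c1OCOC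
F6 | step 2 | 2-hydroxy-4-(2-methylbut-3-en-2-yloxy)benzaldehyde | O=Cc1ccc(OC(C)(C)C=C)cc1O
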